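I decided to judge these two runs by the time each flask lost at its start, not by an order in [X].

common to all: Z 0.800 M; L 0.0240 M

| charge | X | time |
|---|---|---|
| Wednesday's | 1.20 M |  |
| Thursday's | 2.40 M |  |
| Friday's | 5.50 M | 6.7 min |

| run | time / min | [Q] / M |
|---|---|---|
| Wednesday's run | 0.30 | 0.0125 |
| Wednesday's run | 0.90 | 0.0496 |
| Wednesday's run | 1.7 | 0.1110 |
| Wednesday's run | 2.7 | 0.1861 |
| Wednesday's run | 3.9 | 0.2764 |
| Wednesday's run | 5.2 | 0.3755 |
| Wednesday's run | 6.7 | 0.4824 |
| Thursday's run | 0.30 | 0.0153 |
| Thursday's run | 0.90 | 0.0614 |
| Thursday's run | 1.7 | 0.1220 |
| Thursday's run | 2.7 | 0.2021 |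
| Thursday's run | 3.9 | 0.2957 |
| Thursday's run | 5.2 | 0.3958 |
| Thursday's run | 6.7 | 0.5100 |

(readings scatter by 0.002 M)

- reaction order in [X] at the outset, round the charge of the Wednesday's run, defined at two percent of the Z turned into Q
- Q in the Friday's run at 6.7 min, as a share of the Z charged
- which of these the readings show (the second partner kills the catalyst / the catalyst wakes slowly / the product reacts on with the second partner / the product ties up the catalyst / the product binds the second partner)

- Overall: Z + X -> Q, with L as catalyst.
- Constant volume, constant temperature.
- Bound and free are read together.
- "The second partner" is X.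
- An order is taken over about fifteen percent of the charge, up and down.

The bench rule came first. I divided Thursday's [Q] by Wednesday's at one time and took the logarithm of that ratio over the logarithm of the [X] ratio. A ratio of one is the zero of this scale, where X does nothing. At 0.90 min the rule gave an order of 0.308, and at 6.7 min it gave 0.0803. Carried to Friday's [X], the late order put Q at 68.1% of the Z charged. But the early order was 3.84 times the late one, so this was no constant order, and the rule stopped there.

Wednesday's mean rate up to 0.90 min was 0.0551 M min⁻¹. From 1.7 min to 6.7 min it was higher, at 0.0743 M min⁻¹. That straight line meets the time axis at 0.206 min. This crossing is the lost time, the induction period: a flask that runs straight from zero loses none. Thursday's line had slope 0.0776 M min⁻¹ and read 0.128 min.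

So I gave Friday Thursday's last reading plus the whole of Thursday's lost time at Thursday's slope. That made 65.0%, with no gain in slope counted.

The forecast said 0.28, 65.7% and the catalyst wakes slowly, on the ground that “The readings show a lag, not a slowdown”. Its Friday figure stood 0.70 percentage points above mine.

The flask gave 0.28, 65.8% and the catalyst wakes slowly.

    Ja + Z ⇌ LZ, settled at all times (2.930 L mol⁻¹)
    LZ + X ⇌ LZX, settled at all times (24.00 L mol⁻¹)
    LZX → Q + Ja (3.342 min⁻¹)
    L + X → Ja + X (3.690 L mol⁻¹ min⁻¹)

The power-law fit had forecast 69.0% for Friday, higher than the flask. On a straight run from zero, the time to a quarter of the Z charged, doubled, equals the time to half of it, so the first time doubled less the second is the lost time. It came to 0.170 min in Wednesday's run, where the line had read 0.206 min, and 0.0960 min in Thursday's, where it had read 0.128 min.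

(The numbers in the tables are simulated on assumed constants; noise was put on by code.)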